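**Plan**

1. Retrosynthesis: remove three MOM ethers; cut C3–C4 of ring C (retro-hydroacylation) to a ring A benzaldehyde whose O1 carries the enol ether C2=C3 with ring B on C2; take C2=C3 back to an aryl ester C=O and the CHO back to Br; cut the ester at O1 into a ring A phenol and a ring B/D acid.
2. Enabling feature: C4 is an aryl carbonyl carbon on C4a flanked by O1 (on C8a) and the C5 oxygen, C3 is an unsubstituted CH2, and C2 bears H, ring B and O1. This is the acyl–CH2–CH pattern left when a formyl C–H adds across an O1-tethered C2=C3.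
3. Ring A piece: phloroglucinol and acrylic acid give a dihydrocoumarin; MeMgBr opens the lactone, creating the C8 side chain and the single free phenol that becomes O1 (this fixes 8- over 6-substitution); ortho-bromination marks C4a.
4. Ring B/D piece: umbelliferone and MeLi give the 2,2-dimethylchromene (ring D); ortho-formylation, MOM protection and oxidation give the acid.
5. Forward order: the two pieces are joined as an ester at O1, the ester C=O becomes C2=C3, Br becomes the C4 aldehyde, ring C is closed last by C3–C4 bond formation, then deprotection.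
6. Stereochemistry: the only stereocenter, C2 (S), is created in the ring closure by hydride delivery to one face of the enol ether under control of a chiral bisphosphine–rhodium catalyst.

Key step: step 12

Assumptions: flavanone numbering (O1, C2, C3, C4, C4a, C5–C8, C8a) is used; ring A is the phloroglucinol ring, ring B the pendant aryl ring, ring C the pyranone, ring D the dimethylpyran. The ligand antipode that gives (2S) cannot be predicted with certainty; the sense of induction with DTBM-SEGPHOS is to be established in a pilot run.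

**Route**

Step 1
Reactants: 1 phloroglucinol; 2 acrylic acid
Product: 3 5,7-dihydroxychroman-2-one
Conditions: Amberlyst-15, toluene, reflux (Dean–Stark), 1 in excess
Reagents that add atoms: none
Why: Acid-catalysed Friedel–Crafts-type conjugate hydroarylation of acrylic acid by the very nucleophilic arene, then lactonisation onto the neighbouring phenol, should give the dihydrocoumarin; all ring positions of 1 are equivalent, so no regiochemical question arises.

Step 2
Reactants: 3 5,7-dihydroxychroman-2-one
Product: 4 5,7-bis(methoxymethoxy)chroman-2-one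
Conditions: MOMCl (2.4 equiv), iPr2NEt, CH2Cl2, 0 °C → rt
Reagents that add atoms: chloromethyl methyl ether (MOMCl), COCCl
Why: O-alkylation of both phenols with an α-chloro ether under a hindered amine base (Williamson type) should leave the aryl lactone intact.

Step 3
Reactants: 4 5,7-bis(methoxymethoxy)chroman-2-one
Product: 6 2-(3-hydroxy-3-methylbutyl)-3,5-bis(methoxymethoxy)phenol, via ketone phenoxide 5 (not isolated)
Conditions: MeMgBr (3 equiv), THF, 0 °C → rt; then H2O
Reagents that add atoms: methylmagnesium bromide, C[Mg]Br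
Why: Double Grignard addition to the aryl lactone (the first equivalent expels the phenoxide to give ketone 5, the second gives the tertiary alcohol) should release the lactone oxygen as the only free phenol, which is the future O1 next to the chain.

Step 4
Reactants: 6 2-(3-hydroxy-3-methylbutyl)-3,5-bis(methoxymethoxy)phenol
Product: 7 2-bromo-6-(3-hydroxy-3-methylbutyl)-3,5-bis(methoxymethoxy)phenol
Conditions: NBS (1.0 equiv), iPr2NH (10 mol %), CH2Cl2, −78 → 0 °C
Reagents that add atoms: N-bromosuccinimide, O=C1CCC(=O)N1Br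
Why: Amine-catalysed ortho-selective electrophilic bromination of a phenol (the N-bromoamine is delivered by hydrogen bonding to the OH) should go to the only free ortho position, the future C4a, since the position para to OH is shielded between two MOM ethers.

Step 5
Reactants: 8 umbelliferone (7-hydroxycoumarin)
Product: 10 2,2-dimethyl-2H-chromen-7-ol, via diol 9 (not isolated)
Conditions: MeLi (4 equiv), THF, 0 °C → rt; then AcOH, rt
Reagents that add atoms: methyllithium, [Li]C
Why: Double 1,2-addition of methyllithium to the coumarin lactone gives the (Z)-allylic tertiary alcohol 9, which on mild acid should close by allylic cation capture, assisted by the para phenol, to the 2,2-dimethylchromene (classical coumarin-to-chromene conversion).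

Step 6
Reactants: 10 2,2-dimethyl-2H-chromen-7-ol
Product: 12 7-hydroxy-2,2-dimethyl-2H-chromene-6-carbaldehyde, via benzylic alcohol 11 (not isolated)
Conditions: MgCl2, Et3N, (CH2O)n, MeCN, reflux
Reagents that add atoms: paraformaldehyde (as formaldehyde), C=O
Why: Magnesium-phenoxide-directed ortho-formylation (Casnati–Skattebøl reaction: ortho-hydroxymethylation, then hydride transfer to a second formaldehyde) should favour chromene position 6 over position 8, which is wedged between two oxygen substituents.

Step 7
Reactants: 12 7-hydroxy-2,2-dimethyl-2H-chromene-6-carbaldehyde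
Product: 13 7-(methoxymethoxy)-2,2-dimethyl-2H-chromene-6-carbaldehyde
Conditions: MOMCl, iPr2NEt, CH2Cl2, 0 °C → reflux
Reagents that add atoms: chloromethyl methyl ether (MOMCl), COCCl
Why: O-alkylation of the chelated phenol masks the future 2'-OH as an ether that should survive the oxidation, the titanium carbene and the organolithium steps.

Step 8
Reactants: 13 7-(methoxymethoxy)-2,2-dimethyl-2H-chromene-6-carbaldehyde
Product: 14 7-(methoxymethoxy)-2,2-dimethyl-2H-chromene-6-carboxylic acid
Conditions: NaClO2, NaH2PO4, 2-methyl-2-butene, t-BuOH/H2O, rt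
Reagents that add atoms: sodium chlorite, [Na+].[O-]Cl=O
Why: Pinnick oxidation of the aryl aldehyde; the alkene scavenger traps HOCl so that the chromene C=C and the electron-rich ring should not be chlorinated, and the MOM ether is stable at the buffered pH.

Step 9
Reactants: 14 7-(methoxymethoxy)-2,2-dimethyl-2H-chromene-6-carboxylic acid; 7 2-bromo-6-(3-hydroxy-3-methylbutyl)-3,5-bis(methoxymethoxy)phenol
Product: 16 2-bromo-6-(3-hydroxy-3-methylbutyl)-3,5-bis(methoxymethoxy)phenyl 7-(methoxymethoxy)-2,2-dimethyl-2H-chromene-6-carboxylate, via mixed anhydride 15 (not isolated)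
Conditions: 2,4,6-Cl3C6H2COCl, Et3N, THF, rt; then 7, DMAP, toluene, rt → 50 °C
Reagents that add atoms: none
Why: Yamaguchi esterification: DMAP attacks the less hindered carbonyl of mixed anhydride 15 and the acylpyridinium should acylate the acidic, hindered phenol in preference to the tertiary alcohol.

Step 10
Reactants: 16 the aryl ester
Product: 17 4-[3-bromo-2-({1-[7-(methoxymethoxy)-2,2-dimethyl-2H-chromen-6-yl]ethenyl}oxy)-4,6-bis(methoxymethoxy)phenyl]-2-methylbutan-2-ol
Conditions: Tebbe reagent Cp2Ti(μ-CH2)(μ-Cl)AlMe2 (3 equiv), pyridine, THF/toluene, −40 °C → rt; 15 % aq NaOH quench; Et3N-deactivated silica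
Reagents that add atoms: Tebbe reagent, Cp2Ti(μ-CH2)(μ-Cl)AlMe2, C[Al-]1(C)C[Ti]([Cl+]1)(C1C=CC=C1)C1C=CC=C1
Why: Tebbe methylenation of the aryl ester ([2+2] addition of the titanium methylidene to C=O and cycloreversion driven by Ti=O formation) should turn the ester carbonyl into the enol ether C2=C3; the aryl bromide, MOM ethers and chromene are inert and the free tertiary OH only consumes one equivalent of reagent.

Step 11
Reactants: 17 the bromo enol ether
Product: 19 3-(3-hydroxy-3-methylbutyl)-4,6-bis(methoxymethoxy)-2-({1-[7-(methoxymethoxy)-2,2-dimethyl-2H-chromen-6-yl]ethenyl}oxy)benzaldehyde, via aryllithium 18 (not isolated)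
Conditions: n-BuLi (2.2 equiv), THF, −78 °C; DMF, −78 → 0 °C; then H2O
Reagents that add atoms: N,N-dimethylformamide, CN(C)C=O
Why: After deprotonation of the alcohol, bromine–lithium exchange should outrun ortho-lithiation at −78 °C, and aryllithium 18, stabilised by its two ortho oxygens, is formylated by DMF (Bouveault formylation) under fully non-acidic conditions that spare the enol ether.

Step 12
Reactants: 19 the enol ether aldehyde
Product: 20 (2S)-8-(3-hydroxy-3-methylbutyl)-5,7-bis(methoxymethoxy)-2-[7-(methoxymethoxy)-2,2-dimethyl-2H-chromen-6-yl]-2,3-dihydro-4H-chromen-4-one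
Conditions: [Rh(cod)Cl]2 (2.5 mol %), DTBM-SEGPHOS (5.5 mol %; the antipode that gives the (2S) product), Na[B(3,5-(CF3)2C6H3)4] (5 mol %), degassed 1,4-dioxane, 70 °C
Reagents that add atoms: none
Why: Proposed new method: cationic monovalent rhodium should insert into the formyl C–H bond of 19 (the acyl hydride being held by the neighbouring C5 methoxymethoxy oxygen), the enol-ether C=C then inserts into Rh–H with hydride going to the carbon that bears ring B and O1 (C2) and rhodium to the terminal CH2 (C3), and C–C reductive elimination from the seven-membered acyl–alkyl rhodacycle forms C3–C4 and returns monovalent rhodium. The closest known reaction type is the rhodium–bisphosphine-catalysed enantioselective intramolecular hydroacylation of 1,1-disubstituted alkenes in 2-(2-arylallyl)benzaldehydes to 3-aryltetralones, of which 19 is the analogue with O1 in place of the benzylic CH2; an enol ether has not been shown in this role. Ring C closes in a formal 6-endo-trig mode. The single new stereocenter C2 is set in the hydride insertion, the face of the prochiral alkene being chosen by the axially chiral bisphosphine on rhodium (catalyst control, no substrate stereocenter present). The step needs endo closure instead of 5-exo closure to a 2-aryl-2-methylbenzofuran-3-one and must outrun decarbonylation and β-aryloxide loss from the alkylrhodium; exo closure would require a tertiary alkylrhodium and a quaternary carbon, the two ortho oxygens chelate the acyl hydride, and the C8 chain presses the vinyl group towards the formyl group so that insertion and reductive elimination should be fast.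

Step 13
Reactants: 20 the tris-MOM flavanone
Product: 21 (2S)-5,7-dihydroxy-2-(7-hydroxy-2,2-dimethyl-2H-chromen-6-yl)-8-(3-hydroxy-3-methylbutyl)-2,3-dihydro-4H-chromen-4-one
Conditions: HCl (1.25 M in MeOH), 0 °C → 30 °C
Reagents that add atoms: none
Why: Acid-catalysed transacetalisation of the three aryl MOM ethers to dimethoxymethane should free the phenols; the C2 stereocenter is not expected to epimerise under acid (ring opening to the chalcone is base-mediated), and the low temperature should keep the tertiary alcohol and the chromene intact.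

**Compound list**

1 | phloroglucinol | Oc1cc(O)cc(O)c1 | starting material
2 | acrylic acid | C=CC(=O)O | starting material
3 | 5,7-dihydroxychroman-2-one | O=C1CCc2c(O)cc(O)cc2O1 | intermediate
4 | 5,7-bis(methoxymethoxy)chroman-2-one | O=C1CCc2c(OCOC)cc(OCOC)cc2O1 | intermediate
5 | 4-[2-hydroxy-4,6-bis(methoxymethoxy)phenyl]butan-2-one as its bromomagnesium phenoxide | CC(=O)CCc1c(O[Mg]Br)cc(OCOC)cc1OCOC | intermediate
6 | 2-(3-hydroxy-3-methylbutyl)-3,5-bis(methoxymethoxy)phenol | CC(C)(O)CCc1c(O)cc(OCOC)cc1OCOC | intermediate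
7 | 2-bromo-6-(3-hydroxy-3-methylbutyl)-3,5-bis(methoxymethoxy)phenol | CC(C)(O)CCc1c(O)c(Br)c(OCOC)cc1OCOC | intermediate
8 | umbelliferone (7-hydroxy-2H-chromen-2-one) | O=c1ccc2ccc(O)cc2o1 | starting material
9 | 4-[(Z)-3-hydroxy-3-methylbut-1-enyl]benzene-1,3-diol (trilithium salt before acidification) | CC(C)(O)/C=C\c1ccc(O)cc1O | intermediate
10 | 2,2-dimethyl-2H-chromen-7-ol | CC1(C)C=Cc2ccc(O)cc2O1 | intermediate
11 | 6-(hydroxymethyl)-2,2-dimethyl-2H-chromen-7-ol (magnesium phenoxide in the flask) | CC1(C)C=Cc2cc(CO)c(O)cc2O1 | intermediate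
12 | 7-hydroxy-2,2-dimethyl-2H-chromene-6-carbaldehyde | CC1(C)C=Cc2cc(C=O)c(O)cc2O1 | intermediate
13 | 7-(methoxymethoxy)-2,2-dimethyl-2H-chromene-6-carbaldehyde | CC1(C)C=Cc2cc(C=O)c(OCOC)cc2O1 | intermediate
14 | 7-(methoxymethoxy)-2,2-dimethyl-2H-chromene-6-carboxylic acid | CC1(C)C=Cc2cc(C(=O)O)c(OCOC)cc2O1 | intermediate
15 | mixed anhydride of 14 with 2,4,6-trichlorobenzoic acid | CC1(C)C=Cc2cc(C(=O)OC(=O)c3c(Cl)cc(Cl)cc3Cl)c(OCOC)cc2O1 | intermediate
16 | 2-bromo-6-(3-hydroxy-3-methylbutyl)-3,5-bis(methoxymethoxy)phenyl 7-(methoxymethoxy)-2,2-dimethyl-2H-chromene-6-carboxylate | CC(C)(O)CCc1c(OC(=O)c2cc3C=CC(C)(C)Oc3cc2OCOC)c(Br)c(OCOC)cc1OCOC | intermediate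
17 | 4-[3-bromo-2-({1-[7-(methoxymethoxy)-2,2-dimethyl-2H-chromen-6-yl]ethenyl}oxy)-4,6-bis(methoxymethoxy)phenyl]-2-methylbutan-2-ol | CC(C)(O)CCc1c(OC(=C)c2cc3C=CC(C)(C)Oc3cc2OCOC)c(Br)c(OCOC)cc1OCOC | intermediate
18 | aryllithium lithium alkoxide derived from 17 (Li in place of Br, OLi in place of OH) | CC(C)(O[Li])CCc1c(OC(=C)c2cc3C=CC(C)(C)Oc3cc2OCOC)c([Li])c(OCOC)cc1OCOC | intermediate
19 | 3-(3-hydroxy-3-methylbutyl)-4,6-bis(methoxymethoxy)-2-({1-[7-(methoxymethoxy)-2,2-dimethyl-2H-chromen-6-yl]ethenyl}oxy)benzaldehyde | CC(C)(O)CCc1c(OC(=C)c2cc3C=CC(C)(C)Oc3cc2OCOC)c(C=O)c(OCOC)cc1OCOC | intermediate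
20 | (2S)-8-(3-hydroxy-3-methylbutyl)-5,7-bis(methoxymethoxy)-2-[7-(methoxymethoxy)-2,2-dimethyl-2H-chromen-6-yl]-2,3-dihydro-4H-chromen-4-one | CC(C)(O)CCc1c(OCOC)cc(OCOC)c2c1O[C@H](c1cc3c(cc1OCOC)OC(C)(C)C=C3)CC2=O | intermediate
21 | (2S)-5,7-dihydroxy-2-(7-hydroxy-2,2-dimethyl-2H-chromen-6-yl)-8-(3-hydroxy-3-methylbutyl)-2,3-dihydro-4H-chromen-4-one | CC(C)(O)CCc1c(O)cc(O)c2c1O[C@H](c1cc3c(cc1O)OC(C)(C)C=C3)CC2=O | target

**Step count**

Total steps: 13. Longest linear sequence: 9 steps (steps 1–4 and 9–13, or steps 5–8 and 9–13).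

**Steps most likely to fail**

1. Step 12. The hindered, electron-rich acyl rhodium hydride may decarbonylate, the alkene may insert in the opposite sense and close exo, the alkylrhodium may lose the β-aryloxide, or the facial selectivity may be poor. The fallback uses known chemistry, sets out from bromophenol 7 and aldehyde 13 and comes back at 20. Stille coupling of 7 with tributyl(1-ethoxyvinyl)stannane (Pd(PPh3)4, toluene, 100 °C) would give 2-(1-ethoxyethenyl)-6-(3-hydroxy-3-methylbutyl)-3,5-bis(methoxymethoxy)phenol F1, which brief treatment with 1 M HCl in THF would hydrolyse to 1-[2-hydroxy-3-(3-hydroxy-3-methylbutyl)-4,6-bis(methoxymethoxy)phenyl]ethan-1-one F2. Claisen–Schmidt condensation of F2 with 13 (KOH, EtOH, rt) would give (E)-1-[2-hydroxy-3-(3-hydroxy-3-methylbutyl)-4,6-bis(methoxymethoxy)phenyl]-3-[7-(methoxymethoxy)-2,2-dimethyl-2H-chromen-6-yl]prop-2-en-1-one F3. NaOAc in refluxing EtOH would close ring C by oxa-Michael addition of the only free phenol to give the racemic tris-MOM flavanone F4. Preparative HPLC on a chiral stationary phase would separate 20 from its (2R) enantiomer F5, which can be recycled by base-mediated equilibration through F3.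

2. Step 4. Bromination may occur para to the hydroxyl, between the two MOM ethers, or proceed twice. The fallback sets out from phenol 6, uses acid 14, and comes back at aldehyde 19. Magnesium-mediated ortho-formylation of 6 (MgCl2, Et3N, (CH2O)n, MeCN, reflux), whose regiochemistry is dictated by the phenoxide, would give 2-hydroxy-3-(3-hydroxy-3-methylbutyl)-4,6-bis(methoxymethoxy)benzaldehyde F6. Yamaguchi esterification with 14 would give 2-formyl-6-(3-hydroxy-3-methylbutyl)-3,5-bis(methoxymethoxy)phenyl 7-(methoxymethoxy)-2,2-dimethyl-2H-chromene-6-carboxylate F7. HC(OMe)3 with catalytic PPTS in MeOH would mask the aldehyde as the dimethyl acetal ester F8. Tebbe methylenation would give the dimethyl acetal enol ether F9. Because the trioxygenated benzaldehyde acetal ionises far faster than the aryl enol ether is protonated at carbon, wet silica gel with a trace of oxalic acid in CH2Cl2 at 0 °C should unmask 19 selectively.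

3. Step 5. The lithium phenoxide formed first may deactivate the lactone or precipitate, so that the double addition stalls or conjugate addition intervenes. The fallback sets out from 8 and comes back at 10. MOMCl and iPr2NEt would give 7-(methoxymethoxy)-2H-chromen-2-one F10, in which no phenoxide can form. MeLi (2.5 equiv, THF, 0 °C) would give (Z)-2-(3-hydroxy-3-methylbut-1-enyl)-5-(methoxymethoxy)phenol F11, which PPTS in CH2Cl2 would close to 7-(methoxymethoxy)-2,2-dimethyl-2H-chromene F12. HCl in MeOH at room temperature would remove the MOM group and return 10.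

**Further compounds**

F1 | step 12 | 2-(1-ethoxyethenyl)-6-(3-hydroxy-3-methylbutyl)-3,5-bis(methoxymethoxy)phenol | CCOC(=C)c1c(O)c(CCC(C)(C)O)c(OCOC)cc1OCOC
F2 | step 12 | 1-[2-hydroxy-3-(3-hydroxy-3-methylbutyl)-4,6-bis(methoxymethoxy)phenyl]ethan-1-one | CC(=O)c1c(O)c(CCC(C)(C)O)c(OCOC)cc1OCOC
F3 | step 12 | (E)-1-[2-hydroxy-3-(3-hydroxy-3-methylbutyl)-4,6-bis(methoxymethoxy)phenyl]-3-[7-(methoxymethoxy)-2,2-dimethyl-2H-chromen-6-yl]prop-2-en-1-one | CC(C)(O)CCc1c(O)c(C(=O)/C=C/c2cc3C=CC(C)(C)Oc3cc2OCOC)c(OCOC)cc1OCOC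
F4 | step 12 | racemic 8-(3-hydroxy-3-methylbutyl)-5,7-bis(methoxymethoxy)-2-[7-(methoxymethoxy)-2,2-dimethyl-2H-chromen-6-yl]-2,3-dihydro-4H-chromen-4-one | CC(C)(O)CCc1c(OCOC)cc(OCOC)c2c1OC(c1cc3c(cc1OCOC)OC(C)(C)C=C3)CC2=O
F5 | step 12 | (2R)-8-(3-hydroxy-3-methylbutyl)-5,7-bis(methoxymethoxy)-2-[7-(methoxymethoxy)-2,2-dimethyl-2H-chromen-6-yl]-2,3-dihydro-4H-chromen-4-one | CC(C)(O)CCc1c(OCOC)cc(OCOC)c2c1O[C@@H](c1cc3c(cc1OCOC)OC(C)(C)C=C3)CC2=O
F6 | step 4 | 2-hydroxy-3-(3-hydroxy-3-methylbutyl)-4,6-bis(methoxymethoxy)benzaldehyde | CC(C)(O)CCc1c(O)c(C=O)c(OCOC)cc1OCOC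
F7 | step 4 | 2-formyl-6-(3-hydroxy-3-methylbutyl)-3,5-bis(methoxymethoxy)phenyl 7-(methoxymethoxy)-2,2-dimethyl-2H-chromene-6-carboxylate | CC(C)(O)CCc1c(OC(=O)c2cc3C=CC(C)(C)Oc3cc2OCOC)c(C=O)c(OCOC)cc1OCOC
F8 | step 4 | 2-(dimethoxymethyl)-6-(3-hydroxy-3-methylbutyl)-3,5-bis(methoxymethoxy)phenyl 7-(methoxymethoxy)-2,2-dimethyl-2H-chromene-6-carboxylate | CC(C)(O)CCc1c(OC(=O)c2cc3C=CC(C)(C)Oc3cc2OCOC)c(C(OC)OC)c(OCOC)cc1OCOC
F9 | step 4 | 4-[3-(dimethoxymethyl)-2-({1-[7-(methoxymethoxy)-2,2-dimethyl-2H-chromen-6-yl]ethenyl}oxy)-4,6-bis(methoxymethoxy)phenyl]-2-methylbutan-2-ol | CC(C)(O)CCc1c(OC(=C)c2cc3C=CC(C)(C)Oc3cc2OCOC)c(C(OC)OC)c(OCOC)cc1OCOC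
F10 | step 5 | 7-(methoxymethoxy)-2H-chromen-2-one | COCOc1ccc2ccc(=O)oc2c1
F11 | step 5 | (Z)-2-(3-hydroxy-3-methylbut-1-enyl)-5-(methoxymethoxy)phenol | CC(C)(O)/C=C\c1ccc(OCOC)cc1O
F12 | step 5 | 7-(methoxymethoxy)-2,2-dimethyl-2H-chromene | CC1(C)C=Cc2ccc(OCOC)cc2O1
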